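**Remark:** carbons of the fused intermediates carry guaiane numbers (C1 and C5 ring-fusion carbons, C2–C4 the rest of the five-membered ring A, C6–C10 the rest of the seven-membered ring, C11–C13 the lactone side chain, C14 and C15 the methyls on C10 and C4); α is the face of H-1, β the face of the C5–O bond.

## Retrosynthetic overview

1. The target is a 2α-tigloyloxy-13-acetoxy-4α-hydroxy-5β,11-epoxyguaian-8β,12-olide; the esters go on last, C13 comes from formaldehyde on the lactone enolate, and the lactone from oxidation of C12 onto 8β-OH.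
2. Ring A (C1–C5) is closed by silyl enol ether/olefin metathesis (C2=C3), after the oxolane (C5–O–C11) is closed by oxa-Michael addition of 11-OH to a C1=C5 enone.
3. Key disconnection: the seven-membered ring (C1, C5–C10) by an intermolecular rhodium-catalysed (5+2) cycloaddition that forms C5–C6 and C1–C10 together, from siloxy-vinylcyclopropane 10 (C6–C14) and ynone 17 (C1–C5, C15).
4. Enabling feature: in the cycloheptane ring the oxygenated C8 sits at the centre of the five-carbon unit C6–C10 (a 1-siloxy-1-alkenylcyclopropane), and the remaining ring atoms C1 and C5 are the fusion carbons to ring A, whose neighbours C2 (oxygenated, as acyl) and C4 (fully substituted carbinol) bias an alkyne to one orientation.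
5. Ring order: cyclopropane (temporary) → seven-membered ring → oxolane → ring A → lactone; absolute stereochemistry comes from D-ribono-1,4-lactone (C11, relayed to C7, C10, C5, C1, C8, C2) and from an asymmetric allylic etherification (C4).

Key step: step 11

## Route

Step 1
Reactants: 1 D-ribono-1,4-lactone
Product: 2 5-O-(tert-butyldimethylsilyl)-D-ribono-1,4-lactone
Conditions: t-BuMe2SiCl (1.05 equiv), imidazole, DMF, 0 °C
Reagents that add atoms: tert-butyldimethylsilyl chloride, CC(C)(C)[Si](C)(C)Cl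
Why: Selective silyl ether formation at the unhindered primary 5-OH, which reacts much faster than the secondary 2- and 3-OH groups; no stereocentre is touched.

Step 2
Reactants: 2 5-O-(tert-butyldimethylsilyl)-D-ribono-1,4-lactone
Product: 4 (5S)-3-acetoxy-5-[(tert-butyldimethylsilyloxy)methyl]furan-2(5H)-one, via diacetate 3 (not isolated)
Conditions: Ac2O, pyridine, DMAP (cat.), CH2Cl2, 0 °C → rt; then Et3N, rt
Reagents that add atoms: acetic anhydride, CC(=O)OC(C)=O
Why: Acetylation followed by E1cB β-elimination of the 3-acetoxy group from the lactone enolate (the known β-elimination of acylated aldonolactones) gives the enol acetate butenolide; only the former sugar C4 (later C11) stays stereogenic and is not touched.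

Step 3
Reactants: 4 (5S)-3-acetoxy-5-[(tert-butyldimethylsilyloxy)methyl]furan-2(5H)-one
Product: 6 (5S)-3-(tert-butyldimethylsilyloxy)-5-[(tert-butyldimethylsilyloxy)methyl]furan-2(5H)-one, via enol 5 (not isolated)
Conditions: Et3N, MeOH, 0 °C; concentrate; then t-BuMe2SiCl, imidazole, DMF, rt
Reagents that add atoms: tert-butyldimethylsilyl chloride, CC(C)(C)[Si](C)(C)Cl
Why: Transesterification of the activated enol ester frees the enol of the α-keto lactone, which is silylated on oxygen to a robust silyl enol ether; the stereocentre is untouched.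

Step 4
Reactants: 6 (5S)-3-(tert-butyldimethylsilyloxy)-5-[(tert-butyldimethylsilyloxy)methyl]furan-2(5H)-one
Product: 7 (1S,4S,5R)-1-(tert-butyldimethylsilyloxy)-4-[(tert-butyldimethylsilyloxy)methyl]-3-oxabicyclo[3.1.0]hexan-2-one
Conditions: Et2Zn, CF3CO2H, CH2I2, CH2Cl2, 0 °C → rt
Reagents that add atoms: diiodomethane, ICI
Why: Simmons–Smith cyclopropanation of the silyl enol ether with the trifluoroacetate-modified carbenoid CF3CO2ZnCH2I, which is non-basic so C4 cannot epimerise; methylene is delivered anti to the silyloxymethyl group, setting the future C7 and C8, and the ring fusion holds the lactone carbonyl (future C9) cis to the side chain.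

Step 5
Reactants: 7 (1S,4S,5R)-1-(tert-butyldimethylsilyloxy)-4-[(tert-butyldimethylsilyloxy)methyl]-3-oxabicyclo[3.1.0]hexan-2-one
Product: 8 (1S,4S,5R)-1-(tert-butyldimethylsilyloxy)-4-[(tert-butyldimethylsilyloxy)methyl]-3-oxabicyclo[3.1.0]hexan-2-ol (both anomers)
Conditions: i-Bu2AlH (1.1 equiv), CH2Cl2, −78 °C
Reagents that add atoms: none
Why: Partial reduction of a γ-lactone to the lactol, the tetrahedral aluminate being stable at −78 °C; the silyl ethers are inert and no ring stereocentre changes.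

Step 6
Reactants: 8 (1S,4S,5R)-1-(tert-butyldimethylsilyloxy)-4-[(tert-butyldimethylsilyloxy)methyl]-3-oxabicyclo[3.1.0]hexan-2-ol; 9 5-(ethylsulfonyl)-1-phenyl-1H-tetrazole
Product: 10 (1S)-2-(tert-butyldimethylsilyloxy)-1-{(1R,2R)-2-(tert-butyldimethylsilyloxy)-2-[(E)-prop-1-enyl]cyclopropyl}ethanol
Conditions: KN(SiMe3)2 (2.2 equiv), DME, −60 °C → rt
Reagents that add atoms: none
Why: Julia–Kocienski olefination of the ring-opened hydroxy aldehyde; the α-branched aldehyde and the phenyltetrazolyl sulfone anion should give the E alkene, and the former lactone oxygen is released as the free 11-OH.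

Step 7
Reactants: 11 2-methyl-2-vinyloxirane (racemic); 12 4-methoxybenzyl alcohol
Product: 13 (2R)-2-[(4-methoxybenzyl)oxy]-2-methylbut-3-en-1-ol
Conditions: Pd2(dba)3·CHCl3 (1 mol %), (S,S)-N,N'-(cyclohexane-1,2-diyl)bis[2-(diphenylphosphino)benzamide] (3 mol %), BEt3 (1 mol %), CH2Cl2, rt
Reagents that add atoms: none
Why: Zerovalent-palladium-catalysed dynamic kinetic asymmetric allylic etherification of the vinyl epoxide, in which the interconverting π-allyl intermediates take the boron-bound alcohol at the more substituted terminus and the chiral diphosphine sets the quaternary C4 centre; the ligand antipode is the one that gives the R ether.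

Step 8
Reactants: 13 (2R)-2-[(4-methoxybenzyl)oxy]-2-methylbut-3-en-1-ol
Product: 14 (2R)-2-[(4-methoxybenzyl)oxy]-2-methylbut-3-enal
Conditions: Dess–Martin periodinane, CH2Cl2, 0 °C → rt
Reagents that add atoms: none
Why: Dess–Martin oxidation of a primary alcohol under neutral conditions; the α-carbon is fully substituted and cannot epimerise.

Step 9
Reactants: 14 (2R)-2-[(4-methoxybenzyl)oxy]-2-methylbut-3-enal
Product: 15 (3R)-3-[(4-methoxybenzyl)oxy]-3-methylpent-1-en-4-yne
Conditions: dimethyl (1-diazo-2-oxopropyl)phosphonate, K2CO3, MeOH, 0 °C → rt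
Reagents that add atoms: dimethyl (1-diazo-2-oxopropyl)phosphonate, CC(=O)C(=[N+]=[N-])P(=O)(OC)OC
Why: Seyferth–Gilbert homologation with the Ohira–Bestmann reagent converts the non-enolisable aldehyde into the terminal alkyne through a vinylidene carbene 1,2-shift, leaving the quaternary centre untouched.

Step 10
Reactants: 15 (3R)-3-[(4-methoxybenzyl)oxy]-3-methylpent-1-en-4-yne
Product: 17 (5R)-5-[(4-methoxybenzyl)oxy]-5-methylhept-6-en-3-yn-2-one, via lithium acetylide 16 (not isolated)
Conditions: n-BuLi, THF, −78 °C; then N-methoxy-N-methylacetamide, −78 → 0 °C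
Reagents that add atoms: N-methoxy-N-methylacetamide, CC(=O)N(C)OC
Why: Acylation of a lithium acetylide with a Weinreb amide, whose chelated tetrahedral intermediate prevents over-addition, gives the ynone.

Step 11
Reactants: 10 (1S)-2-(tert-butyldimethylsilyloxy)-1-{(1R,2R)-2-(tert-butyldimethylsilyloxy)-2-[(E)-prop-1-enyl]cyclopropyl}ethanol; 17 (5R)-5-[(4-methoxybenzyl)oxy]-5-methylhept-6-en-3-yn-2-one
Product: 18 cyclohepta-1,4-diene with C1=C5 and C8=C9 double bonds: acetyl on C1, (2R)-2-[(4-methoxybenzyl)oxy]but-3-en-2-yl on C5, (1S)-2-(tert-butyldimethylsilyloxy)-1-hydroxyethyl on C7 (7R), tert-butyldimethylsilyloxy on C8, methyl on C10 (10R)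
Conditions: [Rh(CO)2Cl]2 (5 mol %), ClCH2CH2Cl, 80 °C
Reagents that add atoms: none
Why: [Rh(CO)2Cl]2 (monovalent rhodium) binds the propenyl group of 10 and inserts into the less substituted C8–C6 cyclopropane bond to give a rhodacyclohexene (σ-alkyl at C6, π-allyl C8–C9–C10); the alkyne of 17 then inserts into the rhodium–allyl terminus (C1–C10 bond) and reductive elimination forms C5–C6. The closest known reaction type is the rhodium-catalysed intermolecular (5+2) cycloaddition of 1-alkoxy- and 1-siloxy-vinylcyclopropanes with alkynes, ynones included. The only ring closed is the seven-membered carbocycle (C1, C5–C10), formed by two-bond annulation through metallacycle expansion and C(sp3)–C(sp2) reductive elimination rather than by an exo or endo cyclisation; the cyclopropane is consumed. The new stereocentre C10 is controlled by the C7 stereocentre and the E geometry of the propenyl group: both bonds form on the rhodium-bound face of the five-carbon unit, so the side chain that is cis to the alkenyl group on the cyclopropane should end trans to the C10 methyl group (10R), while C7 is carried over unchanged. Two selectivities are needed: cleavage of C8–C6 rather than C8–C7, which the substituent on C7 should enforce, and one orientation of the alkyne, which should follow from the bulky fully substituted C4 carbon staying distal to the first-formed C–C bond and the acyl-bearing carbon bonding to the allyl terminus; the isolated vinyl group and the free hydroxyl should not interfere.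

Step 12
Reactants: 18 cyclohepta-1,4-diene (as above)
Product: 19 5β,11-epoxy ketone: oxolane C5–O–C11 closed, 1α-H, 7α-H, 10α-methyl, 11S, acetyl on C1, C8=C9 tert-butyldimethylsilyl enol ether, 12-O-tert-butyldimethylsilyl, (2R)-2-[(4-methoxybenzyl)oxy]but-3-en-2-yl on C5
Conditions: DBU (1.5 equiv), toluene, 60 °C
Reagents that add atoms: none
Why: Intramolecular oxa-Michael addition (5-exo-trig) of the 11-alkoxide to C5 of the strained tetrasubstituted enone; the tether on the β-oriented C7 side chain delivers oxygen to the β face of C5, and protonation of the enolate anti to the new C–O bond should give 1α-H.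

Step 13
Reactants: 19 5β,11-epoxy ketone (as above)
Product: 21 trimethylsilyl enol ether of 19 (CH2=C(OSiMe3)– on C1), via lithium enolate 20 (not isolated)
Conditions: LiN(iPr)2, THF, −78 °C; then Me3SiCl, Et3N, −78 °C
Reagents that add atoms: chlorotrimethylsilane, C[Si](C)(C)Cl
Why: Kinetic deprotonation of the methyl ketone at the unhindered methyl group (not at the tertiary C1–H, which would trigger retro-Michael opening) and O-silylation give the terminal silyl enol ether; no stereocentre changes.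

Step 14
Reactants: 21 trimethylsilyl enol ether of 19
Product: 23 12-hydroxy-4α-[(4-methoxybenzyl)oxy]-5β,11-epoxyguaiane-2,8-dione (1α-H, 7α-H, 10α-methyl, 11S), via cyclic silyl enol ether 22 (not isolated)
Conditions: second-generation Grubbs catalyst RuCl2(=CHPh)(PCy3)(H2IMes) (5 mol %), toluene, 80 °C; then HF·pyridine, THF, 0 °C → rt
Reagents that add atoms: none
Why: Ring-closing metathesis between the silyl enol ether and the vinyl group on C4 closes ring A as a five-membered cyclic enol ether (C2=C3) with loss of ethene, and fluoride/acid then cleaves both silyl enol ethers and the primary silyl ether under conditions that should not epimerise C1.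

Step 15
Reactants: 23 12-hydroxy-4α-[(4-methoxybenzyl)oxy]-5β,11-epoxyguaiane-2,8-dione
Product: 24 4α-[(4-methoxybenzyl)oxy]-5β,11-epoxyguaiane-2α,8β,12-triol
Conditions: NaBH4, CeCl3·7H2O, MeOH, −40 → 0 °C
Reagents that add atoms: none
Why: Luche reduction of both ketones: at C8 hydride should enter from the α face, syn to the one-carbon bridge C6 and anti to the C5–O–C11 bridge (8β-OH, cis to C11); at C2 it should enter from the β face, antiperiplanar to the axial H-1 and away from the pseudo-axial 4α-benzyloxy group (2α-OH).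

Step 16
Reactants: 24 4α-[(4-methoxybenzyl)oxy]-5β,11-epoxyguaiane-2α,8β,12-triol
Product: 27 2α-hydroxy-4α-[(4-methoxybenzyl)oxy]-5β,11-epoxyguaian-8β,12-olide (11S), via aldehyde 25 (not isolated), via lactol 26 (not isolated)
Conditions: TEMPO (0.2 equiv), PhI(OAc)2 (2.5 equiv), CH2Cl2, rt
Reagents that add atoms: none
Why: Primary-selective oxoammonium oxidation gives the C12 aldehyde, which closes onto the cis 8β-OH to a five-membered lactol that is oxidised further to the γ-lactone (oxidative lactonisation); the secondary 2-OH reacts far more slowly.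

Step 17
Reactants: 27 2α-hydroxy-4α-[(4-methoxybenzyl)oxy]-5β,11-epoxyguaian-8β,12-olide
Product: 29 2α,13-dihydroxy-4α-[(4-methoxybenzyl)oxy]-5β,11-epoxyguaian-8β,12-olide (11R), via lithium enolate 28 (not isolated)
Conditions: LiN(iPr)2 (2.5 equiv), THF, −78 °C; then CH2O (gas, from cracked paraformaldehyde), −78 → −40 °C
Reagents that add atoms: formaldehyde, C=O
Why: Aldol reaction of the α-alkoxy lactone enolate with formaldehyde; C11 is held in both the oxolane and the lactone, so the new carbon can only enter from the exo face and the 11R configuration is fixed by the ring system.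

Step 18
Reactants: 29 2α,13-dihydroxy-4α-[(4-methoxybenzyl)oxy]-5β,11-epoxyguaian-8β,12-olide
Product: 30 13-acetoxy-2α-hydroxy-4α-[(4-methoxybenzyl)oxy]-5β,11-epoxyguaian-8β,12-olide
Conditions: AcCl (1.1 equiv), 2,4,6-collidine, CH2Cl2, −78 °C
Reagents that add atoms: acetyl chloride, CC(=O)Cl
Why: Low-temperature acylation with acetyl chloride and a hindered pyridine base is selective for the primary 13-OH over the secondary 2-OH; no stereocentre is involved.

Step 19
Reactants: 30 13-acetoxy-2α-hydroxy-4α-[(4-methoxybenzyl)oxy]-5β,11-epoxyguaian-8β,12-olide; 31 tiglic acid ((E)-2-methylbut-2-enoic acid)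
Product: 32 13-acetoxy-4α-[(4-methoxybenzyl)oxy]-2α-tigloyloxy-5β,11-epoxyguaian-8β,12-olide
Conditions: 2,4,6-trichlorobenzoyl chloride, Et3N, DMAP, toluene, rt
Reagents that add atoms: none
Why: Yamaguchi esterification through the mixed anhydride acylates the secondary 2α-OH with retention at C2; the E geometry of the tiglate is the stable one and the protected tertiary 4-O cannot react.

Step 20
Reactants: 32 13-acetoxy-4α-[(4-methoxybenzyl)oxy]-2α-tigloyloxy-5β,11-epoxyguaian-8β,12-olide
Product: 33 CNP0112086.1, 13-acetoxy-4α-hydroxy-2α-tigloyloxy-5β,11-epoxyguaian-8β,12-olide (1R,2S,4R,5R,7S,8R,10R,11R)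
Conditions: DDQ, CH2Cl2/pH 7 phosphate buffer, 0 °C → rt
Reagents that add atoms: none
Why: Oxidative cleavage of the 4-methoxybenzyl ether by DDQ (hydride abstraction, hydrolysis of the oxocarbenium ion) frees the tertiary 4α-OH; esters, lactone and the electron-poor tiglate alkene should be inert.

## Compound list

1 | D-ribono-1,4-lactone | O=C1O[C@H](CO)[C@@H](O)[C@H]1O | starting material
2 | 5-O-(tert-butyldimethylsilyl)-D-ribono-1,4-lactone | O=C1O[C@H](CO[Si](C)(C)C(C)(C)C)[C@@H](O)[C@H]1O | intermediate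
3 | 2,3-di-O-acetyl-5-O-(tert-butyldimethylsilyl)-D-ribono-1,4-lactone (not isolated) | O=C1O[C@H](CO[Si](C)(C)C(C)(C)C)[C@@H](OC(C)=O)[C@H]1OC(C)=O | intermediate
4 | (5S)-3-acetoxy-5-[(tert-butyldimethylsilyloxy)methyl]furan-2(5H)-one | O=C1O[C@H](CO[Si](C)(C)C(C)(C)C)C=C1OC(C)=O | intermediate
5 | (5S)-3-hydroxy-5-[(tert-butyldimethylsilyloxy)methyl]furan-2(5H)-one (not isolated) | O=C1O[C@H](CO[Si](C)(C)C(C)(C)C)C=C1O | intermediate
6 | (5S)-3-(tert-butyldimethylsilyloxy)-5-[(tert-butyldimethylsilyloxy)methyl]furan-2(5H)-one | O=C1O[C@H](CO[Si](C)(C)C(C)(C)C)C=C1O[Si](C)(C)C(C)(C)C | intermediate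
7 | (1S,4S,5R)-1-(tert-butyldimethylsilyloxy)-4-[(tert-butyldimethylsilyloxy)methyl]-3-oxabicyclo[3.1.0]hexan-2-one | O=C1O[C@H](CO[Si](C)(C)C(C)(C)C)[C@H]2C[C@@]12O[Si](C)(C)C(C)(C)C | intermediate
8 | (1S,4S,5R)-1-(tert-butyldimethylsilyloxy)-4-[(tert-butyldimethylsilyloxy)methyl]-3-oxabicyclo[3.1.0]hexan-2-ol (both anomers) | OC1O[C@H](CO[Si](C)(C)C(C)(C)C)[C@H]2C[C@@]12O[Si](C)(C)C(C)(C)C | intermediate
9 | 5-(ethylsulfonyl)-1-phenyl-1H-tetrazole | CCS(=O)(=O)c1nnnn1-c1ccccc1 | starting material
10 | (1S)-2-(tert-butyldimethylsilyloxy)-1-{(1R,2R)-2-(tert-butyldimethylsilyloxy)-2-[(E)-prop-1-enyl]cyclopropyl}ethanol | C/C=C/[C@]1(O[Si](C)(C)C(C)(C)C)C[C@@H]1[C@H](O)CO[Si](C)(C)C(C)(C)C | intermediate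
11 | 2-methyl-2-vinyloxirane (racemic) | C=CC1(C)CO1 | starting material
12 | 4-methoxybenzyl alcohol | COc1ccc(CO)cc1 | starting material
13 | (2R)-2-[(4-methoxybenzyl)oxy]-2-methylbut-3-en-1-ol | OC[C@](C)(OCc1ccc(OC)cc1)C=C | intermediate
14 | (2R)-2-[(4-methoxybenzyl)oxy]-2-methylbut-3-enal | O=C[C@](C)(OCc1ccc(OC)cc1)C=C | intermediate
15 | (3R)-3-[(4-methoxybenzyl)oxy]-3-methylpent-1-en-4-yne | C#C[C@](C)(OCc1ccc(OC)cc1)C=C | intermediate
16 | lithium acetylide of 15 (not isolated) | [Li]C#C[C@](C)(OCc1ccc(OC)cc1)C=C | intermediate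
17 | (5R)-5-[(4-methoxybenzyl)oxy]-5-methylhept-6-en-3-yn-2-one | CC(=O)C#C[C@](C)(OCc1ccc(OC)cc1)C=C | intermediate
18 | cyclohepta-1,4-diene from the (5+2) step: C1=C5 and C8=C9; 1-acetyl; 5-[(2R)-2-[(4-methoxybenzyl)oxy]but-3-en-2-yl]; 7R with (1S)-2-(tert-butyldimethylsilyloxy)-1-hydroxyethyl; 8-tert-butyldimethylsilyloxy; 10R-methyl | C=C[C@@](C)(OCc1ccc(OC)cc1)C1=C(C(C)=O)[C@H](C)C=C(O[Si](C)(C)C(C)(C)C)[C@@H]([C@H](O)CO[Si](C)(C)C(C)(C)C)C1 | intermediate
19 | 5β,11-epoxy ketone: 1α-H, 7α-H, 10α-methyl, 11S; 1-acetyl; C8=C9 silyl enol ether; 12-O-silyl; C5 side chain as in 18 | C=C[C@@](C)(OCc1ccc(OC)cc1)[C@@]23C[C@H]([C@@H](CO[Si](C)(C)C(C)(C)C)O3)C(O[Si](C)(C)C(C)(C)C)=C[C@@H](C)[C@@H]2C(C)=O | intermediate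
20 | lithium enolate of 19 at the acetyl methyl (not isolated) | C=C[C@@](C)(OCc1ccc(OC)cc1)[C@@]23C[C@H]([C@@H](CO[Si](C)(C)C(C)(C)C)O3)C(O[Si](C)(C)C(C)(C)C)=C[C@@H](C)[C@@H]2C(O[Li])=C | intermediate
21 | trimethylsilyl enol ether of 19 (1-[1-(trimethylsilyloxy)vinyl]) | C=C[C@@](C)(OCc1ccc(OC)cc1)[C@@]23C[C@H]([C@@H](CO[Si](C)(C)C(C)(C)C)O3)C(O[Si](C)(C)C(C)(C)C)=C[C@@H](C)[C@@H]2C(O[Si](C)(C)C)=C | intermediate
22 | ring A cyclic silyl enol ether: 2-(trimethylsilyloxy)-2-ene, 4α-(4-methoxybenzyl)oxy, 5β,11-epoxy, C8=C9 silyl enol ether, 12-O-silyl (not isolated) | C[Si](C)(C)OC1=C[C@@](C)(OCc4ccc(OC)cc4)[C@@]23C[C@H]([C@@H](CO[Si](C)(C)C(C)(C)C)O3)C(O[Si](C)(C)C(C)(C)C)=C[C@@H](C)[C@H]12 | intermediate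
23 | 12-hydroxy-4α-[(4-methoxybenzyl)oxy]-5β,11-epoxyguaiane-2,8-dione (1α-H, 7α-H, 10α-methyl, 11S) | O=C1C[C@@](C)(OCc4ccc(OC)cc4)[C@@]23C[C@H]([C@@H](CO)O3)C(=O)C[C@@H](C)[C@H]12 | intermediate
24 | 4α-[(4-methoxybenzyl)oxy]-5β,11-epoxyguaiane-2α,8β,12-triol | O[C@H]1C[C@@](C)(OCc4ccc(OC)cc4)[C@@]23C[C@H]([C@@H](CO)O3)[C@@H](C[C@@H](C)[C@H]12)O | intermediate
25 | 2α,8β-dihydroxy-4α-[(4-methoxybenzyl)oxy]-5β,11-epoxyguaian-12-al (not isolated) | O[C@H]1C[C@@](C)(OCc4ccc(OC)cc4)[C@@]23C[C@H]([C@@H](C=O)O3)[C@@H](C[C@@H](C)[C@H]12)O | intermediate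
26 | 8β,12-lactol of 25 (not isolated) | O[C@H]1C[C@@](C)(OCc5ccc(OC)cc5)[C@@]23C[C@H]4[C@@H](C[C@@H](C)[C@H]12)OC(O)[C@H]4O3 | intermediate
27 | 2α-hydroxy-4α-[(4-methoxybenzyl)oxy]-5β,11-epoxyguaian-8β,12-olide (11S) | O[C@H]1C[C@@](C)(OCc5ccc(OC)cc5)[C@@]23C[C@H]4[C@@H](C[C@@H](C)[C@H]12)OC(=O)[C@H]4O3 | intermediate
28 | lithium enolate (2-O-lithium alkoxide) of 27 (not isolated) | [Li]O[C@H]1C[C@@](C)(OCc5ccc(OC)cc5)[C@@]23C[C@H]4[C@@H](C[C@@H](C)[C@H]12)OC(O[Li])=C4O3 | intermediate
29 | 2α,13-dihydroxy-4α-[(4-methoxybenzyl)oxy]-5β,11-epoxyguaian-8β,12-olide (11R) | O[C@H]1C[C@@](C)(OCc5ccc(OC)cc5)[C@@]23C[C@H]4[C@@H](C[C@@H](C)[C@H]12)OC(=O)[C@@]4(CO)O3 | intermediate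
30 | 13-acetoxy-2α-hydroxy-4α-[(4-methoxybenzyl)oxy]-5β,11-epoxyguaian-8β,12-olide | O[C@H]1C[C@@](C)(OCc5ccc(OC)cc5)[C@@]23C[C@H]4[C@@H](C[C@@H](C)[C@H]12)OC(=O)[C@@]4(COC(C)=O)O3 | intermediate
31 | tiglic acid, (E)-2-methylbut-2-enoic acid | C/C=C(\C)C(=O)O | starting material
32 | 13-acetoxy-4α-[(4-methoxybenzyl)oxy]-2α-tigloyloxy-5β,11-epoxyguaian-8β,12-olide | C/C=C(\C)C(=O)O[C@H]1C[C@@](C)(OCc5ccc(OC)cc5)[C@@]23C[C@H]4[C@@H](C[C@@H](C)[C@H]12)OC(=O)[C@@]4(COC(C)=O)O3 | intermediate
33 | CNP0112086.1, 13-acetoxy-4α-hydroxy-2α-tigloyloxy-5β,11-epoxyguaian-8β,12-olide | C/C=C(\C)C(=O)O[C@H]1C[C@@](C)(O)[C@@]23C[C@H]4[C@@H](C[C@@H](C)[C@H]12)OC(=O)[C@@]4(COC(C)=O)O3 | target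

## Step count and risks

Total: 20 steps. Longest linear sequence: 16 steps (steps 1–6, then 11–20); the ynone arm (steps 7–10) is 4 steps.

**Step 11 (key step).** What may go wrong: slow insertion of the hindered internal alkyne into a rhodacycle whose allyl terminus carries a methyl group, so that conversion is low and vinylcyclopropane isomerisation or ring expansion takes over. Fallback: the route would set out from lactol 8. Wittig methylenation (Ph3P=CH2, THF) should give the terminally unsubstituted (1S)-2-(tert-butyldimethylsilyloxy)-1-[(1R,2R)-2-(tert-butyldimethylsilyloxy)-2-vinylcyclopropyl]ethanol F1, the parent substrate type of this cycloaddition. Cycloaddition of it with ynone 17 under the conditions of step 11 should give the 10-nor-methyl cycloheptadiene F2, and oxa-Michael closure as in step 12 the 10-nor-methyl 5β,11-epoxy ketone F3. Saegusa–Ito oxidation of its silyl enol ether (Pd(OAc)2, MeCN) should give the C9=C10 enone F4. Conjugate addition of Me2CuLi in the presence of t-BuMe2SiCl, anti to the oxygen bridge, should then install the 10α-methyl group and regenerate the C8 silyl enol ether, coming back to the route at 19.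

**Step 12.** What may go wrong: the alkoxide may add slowly or reversibly to the twisted, fully substituted enone (retro-Michael opening, silyl migration from the enol ether to the alkoxide). Fallback: the route would set out from 18 and close ring A before the ether bridge. Double silylation (LiN(iPr)2, Me3SiCl) should give the 11-O-trimethylsilyl 2-silyloxydiene F5, and ring-closing metathesis with the second-generation Grubbs catalyst the ring A 2-(trimethylsilyloxy)cyclopentadiene F6. Mild methanolysis (PPTS, MeOH) should give the fused 4α-[(4-methoxybenzyl)oxy]cyclopent-1(5)-en-2-one with free 11-OH F7. Conjugate addition of 11-OH to this planar, fully conjugated enone (DBU or camphorsulfonic acid) should give the bridged cyclopentanone F8, and HF·pyridine would bring the material back to the route at 23.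

**Step 17.** What may go wrong: incomplete enolisation of the strained ring-fusion α-alkoxy lactone, or decomposition of the enolate and retro-aldol loss of formaldehyde on warming. Fallback: the route would set out from triol 24 and move the C–C bond formation to the aldehyde oxidation level. Oxidation with TEMPO and PhI(OAc)2 (1.1 equiv) should stop at lactol 26. Crossed aldol (Tollens) hydroxymethylation with aqueous CH2O and K2CO3 through the ring-opened aldehyde should give the 13-hydroxy lactol F9, because only the C11 epimer with the formyl group syn to 8β-OH can close again. Oxidation of the lactol with Ag2CO3 on Celite (benzene, reflux) would come back to the route at 29.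

Further compounds
F1 | step 11 | (1S)-2-(tert-butyldimethylsilyloxy)-1-[(1R,2R)-2-(tert-butyldimethylsilyloxy)-2-vinylcyclopropyl]ethanol | C=C[C@]1(O[Si](C)(C)C(C)(C)C)C[C@@H]1[C@H](O)CO[Si](C)(C)C(C)(C)C
F2 | step 11 | 10-nor-methyl analogue of cycloheptadiene 18 | C=C[C@@](C)(OCc1ccc(OC)cc1)C1=C(C(C)=O)CC=C(O[Si](C)(C)C(C)(C)C)[C@@H]([C@H](O)CO[Si](C)(C)C(C)(C)C)C1
F3 | step 11 | 10-nor-methyl analogue of 5β,11-epoxy ketone 19 | C=C[C@@](C)(OCc1ccc(OC)cc1)[C@@]23C[C@H]([C@@H](CO[Si](C)(C)C(C)(C)C)O3)C(O[Si](C)(C)C(C)(C)C)=CC[C@@H]2C(C)=O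
F4 | step 11 | 10-nor-methyl 5β,11-epoxy 9-en-8-one (1-acetyl, 12-O-silyl) | C=C[C@@](C)(OCc1ccc(OC)cc1)[C@@]23C[C@H]([C@@H](CO[Si](C)(C)C(C)(C)C)O3)C(=O)C=C[C@@H]2C(C)=O
F5 | step 12 | 11-O-trimethylsilyl ether and 1-[1-(trimethylsilyloxy)vinyl] derivative of 18 | C=C[C@@](C)(OCc1ccc(OC)cc1)C1=C(C(O[Si](C)(C)C)=C)[C@H](C)C=C(O[Si](C)(C)C(C)(C)C)[C@@H]([C@H](O[Si](C)(C)C)CO[Si](C)(C)C(C)(C)C)C1
F6 | step 12 | ring A 2-(trimethylsilyloxy)cyclopenta-1(5),2-diene fused to the cycloheptene (11-O-trimethylsilyl) | C[Si](C)(C)OC1=C[C@@](C)(OCc3ccc(OC)cc3)C2=C1[C@H](C)C=C(O[Si](C)(C)C(C)(C)C)[C@@H]([C@H](O[Si](C)(C)C)CO[Si](C)(C)C(C)(C)C)C2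
F7 | step 12 | fused 4α-[(4-methoxybenzyl)oxy]cyclopent-1(5)-en-2-one with free 11-OH (C8=C9 silyl enol ether, 12-O-silyl) | O=C1C[C@@](C)(OCc3ccc(OC)cc3)C2=C1[C@H](C)C=C(O[Si](C)(C)C(C)(C)C)[C@@H]([C@H](O)CO[Si](C)(C)C(C)(C)C)C2
F8 | step 12 | 4α-[(4-methoxybenzyl)oxy]-5β,11-epoxyguaian-2-one with C8=C9 silyl enol ether and 12-O-silyl | O=C1C[C@@](C)(OCc4ccc(OC)cc4)[C@@]23C[C@H]([C@@H](CO[Si](C)(C)C(C)(C)C)O3)C(O[Si](C)(C)C(C)(C)C)=C[C@@H](C)[C@H]12
F9 | step 17 | 13-hydroxy derivative of lactol 26 (11R) | O[C@H]1C[C@@](C)(OCc5ccc(OC)cc5)[C@@]23C[C@H]4[C@@H](C[C@@H](C)[C@H]12)OC(O)[C@@]4(CO)O3
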